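The route avoids making the crowded C6–C2' bond at all. This bond joins ring A carbon C6, with its two ortho oxygens (C5–O, C7–O), to the carbon next to N1', and it is inherited from the aryl–acetyl bond of phloroacetophenone. The piperidine ring is cut instead at C3'–C4' and C5'–C6'. In one operation a 1,2,4-triazine takes up norbornadiene and loses N2 and cyclopentadiene, building the whole six-membered nitrogen ring as a 2-arylpyridine. The precursor is a 3,6-unsubstituted triazine whose C5 carries the phloroglucinol ring, protected as two small MOM ethers beside the biaryl bond and one benzyl ether para to it. Asymmetric pyridinium hydrogenation and a chiral-pool Mitsunobu/Friedel–Crafts annulation complete the flavanone.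

Key step: step 5

Assumption: SynPhos is taken as the ligand by analogy with the parent N-benzyl 2-phenyl salt; the antipode that gives the (R)-piperidine is chosen by a pilot run.

Step 1
Reactants: 1 2,4,6-trihydroxyacetophenone
Product: 2 1-[4-(benzyloxy)-2,6-dihydroxyphenyl]ethan-1-one
Conditions: BnBr (1.05 equiv), K2CO3 (1.1 equiv), DMF, 0 °C → rt
Reagents that add atoms: benzyl bromide, BrCc1ccccc1
Why: Williamson ether synthesis, in which the 4-OH is the most acidic phenol and the only one not held in a hydrogen bond to the acetyl C=O, so one equivalent of BnBr under weak base should alkylate it preferentially.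

Step 2
Reactants: 2 1-[4-(benzyloxy)-2,6-dihydroxyphenyl]ethan-1-one
Product: 3 1-[4-(benzyloxy)-2,6-bis(methoxymethoxy)phenyl]ethan-1-one
Conditions: NaH (2.4 equiv), MOMCl (2.6 equiv), DMF, 0 °C → rt
Reagents that add atoms: chloromethyl methyl ether (MOMCl), COCCl
Why: Williamson-type O-alkylation to the MOM acetals, in which full deprotonation by NaH breaks the chelation of both phenols and the symmetry of 2 leaves no regiochemical question.

Step 3
Reactants: 3 1-[4-(benzyloxy)-2,6-bis(methoxymethoxy)phenyl]ethan-1-one
Product: 4 2-[4-(benzyloxy)-2,6-bis(methoxymethoxy)phenyl]-2-oxoacetaldehyde (handled as its hydrate)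
Conditions: SeO2 (1.5 equiv), 1,4-dioxane/H2O (30:1), 90 °C
Reagents that add atoms: selenium dioxide, O=[Se]=O
Why: Riley oxidation, in which SeO2 attacks the enol of the aryl methyl ketone and, after sigmatropic shift and loss of selenium, leaves the α-keto aldehyde, the acetyl methyl group being the only enolisable position in 3.

Step 4
Reactants: 4 2-[4-(benzyloxy)-2,6-bis(methoxymethoxy)phenyl]-2-oxoacetaldehyde; 5 formamidine acetate; 6 hydrazine monohydrate
Product: 8 5-[4-(benzyloxy)-2,6-bis(methoxymethoxy)phenyl]-1,2,4-triazine, via formamidrazone 7 (not isolated)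
Conditions: 5 (3 equiv), 6 (1.2 equiv), MeOH, −10 °C, 20 min; then 4, 0 °C → rt; AcOH (cat.), 50 °C
Reagents that add atoms: none
Why: Amidrazone/1,2-dicarbonyl condensation to a 1,2,4-triazine, in which the hydrazine NH2 of formamidrazone condenses with the unhindered aldehyde carbon (which becomes C6) and the amidine NH2 then closes onto the aryl ketone, placing the aryl group on C5.

Step 5
Reactants: 8 5-[4-(benzyloxy)-2,6-bis(methoxymethoxy)phenyl]-1,2,4-triazine; 9 bicyclo[2.2.1]hepta-2,5-diene (norbornadiene)
Product: 12 2-[4-(benzyloxy)-2,6-bis(methoxymethoxy)phenyl]pyridine, via bridged cycloadduct 10 (not isolated), via fused dihydropyridine 11 (not isolated)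
Conditions: 9 (10 equiv), 1,2-dichlorobenzene, 140 °C, sealed tube
Reagents that add atoms: none
Why: Inverse-electron-demand Diels–Alder reaction, in which the low-lying LUMO of the triazine takes up the strained C=C of norbornadiene across C3 and C6 in a concerted suprafacial [4+2] addition to give bridged adduct 10, which expels N2 by retro-[4+2] to give dihydropyridine 11 and then cyclopentadiene by a second retro-[4+2], so that aromatisation drives the cascade to pyridine 12. The closest known reaction type is the Boger-type conversion of 1,2,4-triazines into pyridines with norbornadiene as an acetylene equivalent. The one new ring, the six-membered nitrogen ring (N1', C2' to C6'), is closed by cycloaddition, with C3'–C4' and C5'–C6' formed in the same step and no end-on ring closure involved, and triazine C5 becomes C2' while N4 becomes N1'. No stereocentre is created, because the sp3 centres of 10 and 11 disappear on aromatisation, so facial and exo/endo selectivity do not matter. The step needs addition across C3/C6 and not across N2/C5, which the ring nitrogens secure by placing the reactive diene termini at C3 and C6 while the aryl group blocks C5; the symmetric dienophile makes both orientations converge on the same pyridine, and the unsubstituted C3 and the small MOM ethers keep the diene termini accessible.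

Step 6
Reactants: 12 2-[4-(benzyloxy)-2,6-bis(methoxymethoxy)phenyl]pyridine
Product: 13 1-benzyl-2-[4-(benzyloxy)-2,6-bis(methoxymethoxy)phenyl]pyridin-1-ium bromide
Conditions: BnBr (3 equiv), MeCN, 80 °C
Reagents that add atoms: benzyl bromide, BrCc1ccccc1
Why: Menshutkin N-alkylation, in which the pyridine nitrogen is the only nucleophile in 12 and the bromide salt formed is the activated substrate that the [Ir(cod)Cl]2/bisphosphine hydrogenation requires.

Step 7
Reactants: 13 1-benzyl-2-[4-(benzyloxy)-2,6-bis(methoxymethoxy)phenyl]pyridin-1-ium bromide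
Product: 14 (2R)-1-benzyl-2-[4-(benzyloxy)-2,6-bis(methoxymethoxy)phenyl]piperidine
Conditions: [Ir(cod)Cl]2 (1 mol%), SynPhos (2.2 mol%, whichever antipode gives (R)-14), H2 (40 bar), PhMe/CH2Cl2 (1:1), 30 °C; then aq. Na2CO3
Reagents that add atoms: none
Why: Asymmetric hydrogenation of an N-benzyl 2-arylpyridinium bromide with [Ir(cod)Cl]2/SynPhos, in which stepwise hydride transfer and enamine–iminium tautomerisation end with hydride delivery to one face of the C2'=N iminium inside the chiral pocket of the ligand, so the chosen ligand antipode sets (R) at C2' while the benzyl ethers and MOM acetals are left untouched by the homogeneous catalyst.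

Step 8
Reactants: 14 (2R)-1-benzyl-2-[4-(benzyloxy)-2,6-bis(methoxymethoxy)phenyl]piperidine
Product: 15 3,5-bis(methoxymethoxy)-4-[(2R)-piperidin-2-yl]phenol
Conditions: H2 (1–3 bar), Pd(OH)2/C, AcOH (2 equiv), MeOH, rt; then aq. NaHCO3
Reagents that add atoms: none
Why: Hydrogenolysis over Pd(OH)2/C, which cleaves the exocyclic O–CH2Ph and N–CH2Ph bonds, whereas the ring C2'–N bond, flanked by two ortho substituents that keep the arene from lying flat on the metal, should be retained with C2' unchanged.

Step 9
Reactants: 15 3,5-bis(methoxymethoxy)-4-[(2R)-piperidin-2-yl]phenol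
Product: 16 3,5-bis(methoxymethoxy)-4-[(2R)-1-methylpiperidin-2-yl]phenol
Conditions: 37% aq. HCHO (1.2 equiv), NaBH(OAc)3 (2 equiv), ClCH2CH2Cl, 0 °C → rt
Reagents that add atoms: formaldehyde, C=O
Why: Reductive amination, in which the secondary amine forms an iminium ion with formaldehyde that NaBH(OAc)3 reduces faster than the phenol ring can be hydroxymethylated, without involving the stereocentre.

Step 10
Reactants: 16 3,5-bis(methoxymethoxy)-4-[(2R)-1-methylpiperidin-2-yl]phenol; 17 ethyl (3R)-3-hydroxy-3-phenylpropanoate
Product: 18 ethyl (3S)-3-{3,5-bis(methoxymethoxy)-4-[(2R)-1-methylpiperidin-2-yl]phenoxy}-3-phenylpropanoate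
Conditions: PPh3 (1.5 equiv), DIAD (1.5 equiv, slow addition), toluene, 0 °C → rt
Reagents that add atoms: none
Why: Mitsunobu etherification, in which the phenol displaces the benzylic oxyphosphonium group in an SN2 step with inversion, turning the (R)-carbinol of 17 into the (S)-configured aryl ether carbon that becomes C2.

Step 11
Reactants: 18 ethyl (3S)-3-{3,5-bis(methoxymethoxy)-4-[(2R)-1-methylpiperidin-2-yl]phenoxy}-3-phenylpropanoate
Product: 19 (3S)-3-{3,5-bis(methoxymethoxy)-4-[(2R)-1-methylpiperidin-2-yl]phenoxy}-3-phenylpropanoic acid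
Conditions: LiOH·H2O (2 equiv), THF/H2O (3:1), 0 °C → rt; then 1 M HCl to pH 6–7
Reagents that add atoms: lithium hydroxide monohydrate, [Li+].[OH-].O
Why: Saponification, in which hydroxide adds to the ester carbonyl at low temperature faster than the ester enolate can expel the aryloxide, and neither stereocentre carries a proton acidic enough to epimerise.

Step 12
Reactants: 19 (3S)-3-{3,5-bis(methoxymethoxy)-4-[(2R)-1-methylpiperidin-2-yl]phenoxy}-3-phenylpropanoic acid
Product: 21 (2S)-5,7-bis(methoxymethoxy)-6-[(2R)-1-methylpiperidin-2-yl]-2-phenyl-2,3-dihydro-4H-chromen-4-one, via mixed trifluoroacetic anhydride 20 (not isolated)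
Conditions: TFA (1.1 equiv), then TFAA (3 equiv), CH2Cl2, 0 °C → rt; then aq. NaHCO3
Reagents that add atoms: none
Why: Intramolecular Friedel–Crafts acylation through the mixed anhydride, in which the phloroglucinol-type ring is attacked ortho to the ether oxygen (the two such positions are equivalent by symmetry) to close the six-membered ketone ring, the amine being masked as its ammonium salt and C2 not being a reacting centre.

Step 13
Reactants: 21 (2S)-5,7-bis(methoxymethoxy)-6-[(2R)-1-methylpiperidin-2-yl]-2-phenyl-2,3-dihydro-4H-chromen-4-one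
Product: 22 (2S)-5,7-dihydroxy-6-[(2R)-1-methylpiperidin-2-yl]-2-phenyl-2,3-dihydro-4H-chromen-4-one (CNP0404761.1)
Conditions: 1.25 M HCl in MeOH, 0 °C → rt; then aq. NaHCO3 to pH 8
Reagents that add atoms: none
Why: Acid-catalysed transacetalisation of the two aryl MOM ethers to methanol, under conditions in which the flavanone C2 and the protonated benzylic amine centre C2' should keep their configuration, the free base being released on neutralisation.

Compound list
1 | 2,4,6-trihydroxyacetophenone | CC(=O)c1c(O)cc(O)cc1O | starting material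
2 | 1-[4-(benzyloxy)-2,6-dihydroxyphenyl]ethan-1-one | CC(=O)c1c(O)cc(OCc2ccccc2)cc1O | intermediate
3 | 1-[4-(benzyloxy)-2,6-bis(methoxymethoxy)phenyl]ethan-1-one | CC(=O)c1c(OCOC)cc(OCc2ccccc2)cc1OCOC | intermediate
4 | 2-[4-(benzyloxy)-2,6-bis(methoxymethoxy)phenyl]-2-oxoacetaldehyde | O=CC(=O)c1c(OCOC)cc(OCc2ccccc2)cc1OCOC | intermediate
5 | formamidine acetate | CC(=O)O.N=CN | starting material
6 | hydrazine monohydrate | NN.O | starting material
7 | formamidrazone (formimidohydrazide, present as its acetate salt) | NC=NN | intermediate (not isolated)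
8 | 5-[4-(benzyloxy)-2,6-bis(methoxymethoxy)phenyl]-1,2,4-triazine | COCOc1cc(OCc2ccccc2)cc(OCOC)c1-c1cnncn1 | intermediate
9 | bicyclo[2.2.1]hepta-2,5-diene (norbornadiene) | C1C2C=CC1C=C2 | starting material
10 | bridged [4+2] cycloadduct of 8 and 9 across triazine C3 and C6, N=N bridge intact (racemic, no stereodescriptors given) | C12N=NC(N=C1c1c(OCOC)cc(OCc3ccccc3)cc1OCOC)C1C2C2C=CC1C2 | intermediate (not isolated)
11 | norbornene-fused 2-aryl-4,5-dihydropyridine formed from 10 by loss of N2 (racemic, no stereodescriptors given) | N1=CC2C(C=C1c1c(OCOC)cc(OCc3ccccc3)cc1OCOC)C1C=CC2C1 | intermediate (not isolated)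
12 | 2-[4-(benzyloxy)-2,6-bis(methoxymethoxy)phenyl]pyridine | COCOc1cc(OCc2ccccc2)cc(OCOC)c1-c1ccccn1 | intermediate
13 | 1-benzyl-2-[4-(benzyloxy)-2,6-bis(methoxymethoxy)phenyl]pyridin-1-ium bromide | COCOc1cc(OCc2ccccc2)cc(OCOC)c1-c1cccc[n+]1Cc1ccccc1.[Br-] | intermediate
14 | (2R)-1-benzyl-2-[4-(benzyloxy)-2,6-bis(methoxymethoxy)phenyl]piperidine | C(N1CCCC[C@@H]1c1c(OCOC)cc(OCc2ccccc2)cc1OCOC)c1ccccc1 | intermediate
15 | 3,5-bis(methoxymethoxy)-4-[(2R)-piperidin-2-yl]phenol | N1CCCC[C@@H]1c1c(OCOC)cc(O)cc1OCOC | intermediate
16 | 3,5-bis(methoxymethoxy)-4-[(2R)-1-methylpiperidin-2-yl]phenol | CN1CCCC[C@@H]1c1c(OCOC)cc(O)cc1OCOC | intermediate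
17 | ethyl (3R)-3-hydroxy-3-phenylpropanoate | CCOC(=O)C[C@H](c1ccccc1)O | starting material
18 | ethyl (3S)-3-{3,5-bis(methoxymethoxy)-4-[(2R)-1-methylpiperidin-2-yl]phenoxy}-3-phenylpropanoate | CCOC(=O)C[C@@H](c1ccccc1)Oc1cc(OCOC)c([C@H]2CCCCN2C)c(OCOC)c1 | intermediate
19 | (3S)-3-{3,5-bis(methoxymethoxy)-4-[(2R)-1-methylpiperidin-2-yl]phenoxy}-3-phenylpropanoic acid | OC(=O)C[C@@H](c1ccccc1)Oc1cc(OCOC)c([C@H]2CCCCN2C)c(OCOC)c1 | intermediate
20 | (3S)-3-{3,5-bis(methoxymethoxy)-4-[(2R)-1-methylpiperidin-2-yl]phenoxy}-3-phenylpropanoic trifluoroacetic anhydride | O=C(C[C@@H](c1ccccc1)Oc1cc(OCOC)c([C@H]2CCCCN2C)c(OCOC)c1)OC(=O)C(F)(F)F | intermediate (not isolated)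
21 | (2S)-5,7-bis(methoxymethoxy)-6-[(2R)-1-methylpiperidin-2-yl]-2-phenyl-2,3-dihydro-4H-chromen-4-one | CN1CCCC[C@@H]1c1c(OCOC)cc2c(c1OCOC)C(=O)C[C@@H](c1ccccc1)O2 | intermediate
22 | (2S)-5,7-dihydroxy-6-[(2R)-1-methylpiperidin-2-yl]-2-phenyl-2,3-dihydro-4H-chromen-4-one (CNP0404761.1) | CN1CCCC[C@@H]1c1c(O)cc2c(c1O)C(=O)C[C@@H](c1ccccc1)O2 | target

Total step count: 13. Longest linear sequence: 13 steps (1 to 22); compounds 5, 6, 9 and 17 are bought.

Steps most likely to fail

Step 7. The aryl ring stands perpendicular to the heterocycle and holds one OMOM group over each face of the C2'=N iminium, so the last hydride transfer may be slow (reduction stalling at a tetrahydropyridine) or may proceed with poor facial selectivity. The fallback gives up catalyst control and sets out from pyridinium bromide 13: hydrogenation over PtO2 (H2, MeOH, rt; aq. Na2CO3) should give racemic 1-benzyl-2-[4-(benzyloxy)-2,6-bis(methoxymethoxy)phenyl]piperidine F1. This is separated into its enantiomers by preparative chromatography on a chiral stationary phase, and the (R)-enantiomer rejoins the route as 14.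

Step 5. The cycloaddition may be too slow, because the twisted aryl group crowds the C6 terminus of the diene, and the triazine or the MOM acetals may decompose at the temperature needed. The fallback puts an activating, later traceless ester on C3 and sets out from glyoxal 4. Condensation with ethyl oxalamidrazonate (CCOC(=O)C(N)=NN; EtOH, rt → 60 °C) should give ethyl 5-[4-(benzyloxy)-2,6-bis(methoxymethoxy)phenyl]-1,2,4-triazine-3-carboxylate F2. Its lowered LUMO should let norbornadiene 9 add at 80–110 °C to give ethyl 6-[4-(benzyloxy)-2,6-bis(methoxymethoxy)phenyl]pyridine-2-carboxylate F3. Saponification (LiOH·H2O, THF/H2O) gives 6-[4-(benzyloxy)-2,6-bis(methoxymethoxy)phenyl]pyridine-2-carboxylic acid F4. Thermal decarboxylation of this picolinic acid (Hammick-type pathway; Cu2O, 1,10-phenanthroline, NMP/quinoline, 170 °C) returns to pyridine 12.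

Step 12. The acid set free during acylation may strip the MOM acetals before the ring has closed, or may ionise the benzylic C–O bond, which would mean loss of configuration at the future C2 or elimination to a cinnamic acid. The fallback closes the ring under basic conditions by a Parham-type cyclisation and sets out from phenol 16 and ester 17. Monobromination of 16 ortho to the hydroxyl group (NBS, 1.0 equiv, CH2Cl2, −78 °C → 0 °C, amine pre-protonated with TFA) should give 2-bromo-3,5-bis(methoxymethoxy)-4-[(2R)-1-methylpiperidin-2-yl]phenol F5. Ester 17 is converted with MeNHOMe·HCl and i-PrMgCl (THF, −20 °C) into (3R)-3-hydroxy-N-methoxy-N-methyl-3-phenylpropanamide F6. Mitsunobu coupling of the two (PPh3, DIAD, toluene, inversion) gives (3S)-3-{2-bromo-3,5-bis(methoxymethoxy)-4-[(2R)-1-methylpiperidin-2-yl]phenoxy}-N-methoxy-N-methyl-3-phenylpropanamide F7. Bromine–lithium exchange (n-BuLi, THF, −100 °C → −78 °C) and attack of the aryllithium on the Weinreb amide should close the ketone ring and return to flavanone 21.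

Further compounds
F1 | step 7 | rac-1-benzyl-2-[4-(benzyloxy)-2,6-bis(methoxymethoxy)phenyl]piperidine | C(N1CCCCC1c1c(OCOC)cc(OCc2ccccc2)cc1OCOC)c1ccccc1
F2 | step 5 | ethyl 5-[4-(benzyloxy)-2,6-bis(methoxymethoxy)phenyl]-1,2,4-triazine-3-carboxylate | CCOC(=O)c1nncc(n1)-c1c(OCOC)cc(OCc2ccccc2)cc1OCOC
F3 | step 5 | ethyl 6-[4-(benzyloxy)-2,6-bis(methoxymethoxy)phenyl]pyridine-2-carboxylate | CCOC(=O)c1cccc(n1)-c1c(OCOC)cc(OCc2ccccc2)cc1OCOC
F4 | step 5 | 6-[4-(benzyloxy)-2,6-bis(methoxymethoxy)phenyl]pyridine-2-carboxylic acid | OC(=O)c1cccc(n1)-c1c(OCOC)cc(OCc2ccccc2)cc1OCOC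
F5 | step 12 | 2-bromo-3,5-bis(methoxymethoxy)-4-[(2R)-1-methylpiperidin-2-yl]phenol | CN1CCCC[C@@H]1c1c(OCOC)cc(O)c(Br)c1OCOC
F6 | step 12 | (3R)-3-hydroxy-N-methoxy-N-methyl-3-phenylpropanamide | CON(C)C(=O)C[C@H](c1ccccc1)O
F7 | step 12 | (3S)-3-{2-bromo-3,5-bis(methoxymethoxy)-4-[(2R)-1-methylpiperidin-2-yl]phenoxy}-N-methoxy-N-methyl-3-phenylpropanamide | CON(C)C(=O)C[C@@H](c1ccccc1)Oc1cc(OCOC)c([C@H]2CCCCN2C)c(OCOC)c1Br
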